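The ring oxygen of the γ-lactone (ring O–C6–C7–C11–C12) sits on C6, and C6 is also allylic to the Z-alkene C4=C5 of the ten-membered ring; everything rests on this. The lactone is therefore closed last, from a C12 acid and a C5=C6 alkene. One-pot phenylselenolactonisation and selenoxide elimination should form the O–C6 bond, set C6, and shift the alkene to C4=C5 with Z geometry, consuming a temporary stereocentre at C4. The precursor is a (5Z)-cyclodecene acid that already holds the 1,10-epoxide and both esters. It should arise by ring-closing metathesis of a seco-diene assembled from three small fragments under reagent control.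

Key step: step 19

Remark: locants follow germacrane numbering throughout (ring carbons C1–C10, C11–C13 the methylene-carboxyl unit on C7, C14 the methyl on C10, C15 the methyl on C4); acyclic intermediates also carry systematic names.

Step 1
Reactants: 1 pent-3-yn-1-ol
Product: 2 tert-butyldimethyl(pent-3-yn-1-yloxy)silane
Conditions: TBSCl, imidazole, DMF, rt
Reagents that add atoms: tert-butyldimethylsilyl chloride, CC(C)(C)[Si](C)(C)Cl
Why: Silyl ether formation at the primary alcohol should protect the future C3 oxygen through the organometallic steps.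

Step 2
Reactants: 2 tert-butyldimethyl(pent-3-yn-1-yloxy)silane
Product: 4 (E)-tert-butyl[(4-iodopent-3-en-1-yl)oxy]dimethylsilane, via alkenylzirconocene 3 (not isolated)
Conditions: Cp2Zr(H)Cl (1.5 equiv), THF, rt → 45 °C; then I2, 0 °C
Reagents that add atoms: iodine, II
Why: Hydrozirconation adds H and Zr syn and equilibrates the metal to the less hindered methyl-bearing carbon, and iodinolysis with retention should give the E-trisubstituted vinyl iodide that becomes C10=C1.

Step 3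
Reactants: 5 (2E)-penta-2,4-dien-1-ol
Product: 6 [(2R,3R)-3-ethenyloxiran-2-yl]methanol
Conditions: Ti(OiPr)4 (10 mol%), D-(−)-diisopropyl tartrate (12 mol%), t-BuOOH, 4 Å MS, CH2Cl2, −20 °C
Reagents that add atoms: tert-butyl hydroperoxide, CC(C)(C)OO
Why: Sharpless asymmetric epoxidation touches only the allylic alkene, and the D-tartrate ligand should deliver oxygen to the face that gives the (2R,3R)-epoxide, which fixes C8.

Step 4
Reactants: 6 [(2R,3R)-3-ethenyloxiran-2-yl]methanol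
Product: 7 (2S,3R)-3-ethenyl-5-(trimethylsilyl)pent-4-yne-1,2-diol
Conditions: Me3SiC≡CH, n-BuLi, then Et2AlCl, toluene, 0 °C (Et2AlC≡CSiMe3, 3 equiv); add 6, 0 °C → rt; aq. potassium sodium tartrate
Reagents that add atoms: ethynyltrimethylsilane, C#C[Si](C)(C)C
Why: The alkynylalane binds the alkoxide and should open the epoxide by SN2 attack at the vinyl-activated carbon remote from the CH2O group, with inversion, which sets C7 anti to the C8 oxygen.

Step 5
Reactants: 7 (2S,3R)-3-ethenyl-5-(trimethylsilyl)pent-4-yne-1,2-diol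
Product: 9 trimethyl{(3R)-3-[(2S)-oxiran-2-yl]pent-4-en-1-yn-1-yl}silane, via primary tosylate 8 (not isolated)
Conditions: NaH (2.2 equiv), 1-(p-toluenesulfonyl)imidazole, THF, 0 °C → rt
Reagents that add atoms: none
Why: Selective sulfonylation of the primary alkoxide and intramolecular Williamson closure (3-exo-tet) should give the terminal epoxide without touching the C8–O bond.

Step 6
Reactants: 10 methyl (2Z)-2-methylbut-2-enoate (methyl angelate)
Product: 11 (2Z)-2-methylbut-2-en-1-ol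
Conditions: i-Bu2AlH (2.2 equiv), CH2Cl2, −78 → 0 °C; aq. potassium sodium tartrate
Reagents that add atoms: none
Why: 1,2-Reduction of the enoate by the aluminium hydride should give the allylic alcohol with the Z geometry intact.

Step 7
Reactants: 11 (2Z)-2-methylbut-2-en-1-ol
Product: 12 [(2R,3S)-2,3-dimethyloxiran-2-yl]methanol
Conditions: Ti(OiPr)4 (10 mol%), D-(−)-diethyl tartrate (12 mol%), t-BuOOH, 4 Å MS, CH2Cl2, −20 °C
Reagents that add atoms: tert-butyl hydroperoxide, CC(C)(C)OO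
Why: Sharpless asymmetric epoxidation with the D-tartrate should give the (2R,3S)-epoxy alcohol, and the Z-alkene fixes the cis relation of CH2OH and the C3 methyl.

Step 8
Reactants: 12 [(2R,3S)-2,3-dimethyloxiran-2-yl]methanol
Product: 14 (2S,3S)-2,3-dimethyloxirane-2-carboxylic acid, via epoxy aldehyde 13 (not isolated)
Conditions: RuCl3 (2 mol%), NaIO4 (4 equiv), MeCN/EtOAc/H2O, rt
Reagents that add atoms: water, O; sodium periodate, [Na+].[O-]I(=O)(=O)=O
Why: Ruthenium tetroxide formed in the flask should oxidise the primary alcohol through the aldehyde hydrate to the acid without touching either stereocentre (the descriptor at C2 changes only because the priorities change).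

Step 9
Reactants: 4 (E)-tert-butyl[(4-iodopent-3-en-1-yl)oxy]dimethylsilane; 9 trimethyl{(3R)-3-[(2S)-oxiran-2-yl]pent-4-en-1-yn-1-yl}silane
Product: 16 (3R,4R,6E)-9-{[tert-butyl(dimethyl)silyl]oxy}-3-ethenyl-6-methyl-1-(trimethylsilyl)non-6-en-1-yn-4-ol, via vinyllithium 15 (not isolated)
Conditions: 4, t-BuLi (2 equiv), Et2O, −78 °C; then BF3·OEt2 and 9, −78 °C
Reagents that add atoms: none
Why: Iodine–lithium exchange keeps the alkene geometry, and the BF3-assisted SN2 opening at the CH2 terminus of the epoxide should join C9 to C10 and free the C8 hydroxyl.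

Step 10
Reactants: 16 (3R,4R,6E)-9-{[tert-butyl(dimethyl)silyl]oxy}-3-ethenyl-6-methyl-1-(trimethylsilyl)non-6-en-1-yn-4-ol; 14 (2S,3S)-2,3-dimethyloxirane-2-carboxylic acid
Product: 18 (3R,4R,6E)-9-{[tert-butyl(dimethyl)silyl]oxy}-3-ethenyl-6-methyl-1-(trimethylsilyl)non-6-en-1-yn-4-yl (2S,3S)-2,3-dimethyloxirane-2-carboxylate, via mixed anhydride 17 (not isolated)
Conditions: 14, 2,4,6-trichlorobenzoyl chloride, Et3N, toluene, rt; then 16, DMAP, rt → 40 °C
Reagents that add atoms: none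
Why: Yamaguchi esterification should acylate the hindered C8 hydroxyl with retention, and the quaternary epoxy acid cannot epimerise or isomerise under the basic conditions.

Step 11
Reactants: 18 (3R,4R,6E)-9-{[tert-butyl(dimethyl)silyl]oxy}-3-ethenyl-6-methyl-1-(trimethylsilyl)non-6-en-1-yn-4-yl (2S,3S)-2,3-dimethyloxirane-2-carboxylate
Product: 19 (3R,4R,6E)-3-ethenyl-9-hydroxy-6-methylnon-6-en-1-yn-4-yl (2S,3S)-2,3-dimethyloxirane-2-carboxylate
Conditions: TBAF (2.5 equiv), AcOH (2.5 equiv), THF, 0 °C → rt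
Reagents that add atoms: none
Why: Buffered fluoride should cleave the O–Si bond and the alkynyl C–Si bond in one operation, leaving the esters and the acidic C7–H untouched.

Step 12
Reactants: 19 (3R,4R,6E)-3-ethenyl-9-hydroxy-6-methylnon-6-en-1-yn-4-yl (2S,3S)-2,3-dimethyloxirane-2-carboxylate
Product: 20 (3R,4R,6E)-3-ethenyl-6-methyl-9-oxonon-6-en-1-yn-4-yl (2S,3S)-2,3-dimethyloxirane-2-carboxylate
Conditions: Dess–Martin periodinane, NaHCO3, CH2Cl2, 0 °C; used crude
Reagents that add atoms: none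
Why: Buffered Dess–Martin oxidation should give the β,γ-unsaturated aldehyde without moving the C1=C10 alkene into conjugation.

Step 13
Reactants: 20 (3R,4R,6E)-3-ethenyl-6-methyl-9-oxonon-6-en-1-yn-4-yl (2S,3S)-2,3-dimethyloxirane-2-carboxylate
Product: 21 (3R,4R,6E,9S,10S)-3-ethenyl-9-hydroxy-6,10-dimethyldodeca-6,11-dien-1-yn-4-yl (2S,3S)-2,3-dimethyloxirane-2-carboxylate
Conditions: (Z)-crotyl-B(pin) (1.5 equiv), (R)-TRIP [(R)-3,3′-bis(2,4,6-triisopropylphenyl)-1,1′-binaphthyl-2,2′-diyl hydrogen phosphate, 5 mol%; the enantiomer that directs attack to the Re face of the aldehyde], 4 Å MS, toluene, −30 °C; aq. NaHCO3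
Reagents that add atoms: (Z)-crotylboronic acid pinacol ester, C/C=C\CB1OC(C)(C)C(C)(C)O1
Why: Chiral phosphoric acid-catalysed crotylboration runs through a closed chair transition state, so the Z-crotyl reagent should give the syn adduct and the catalyst the 3S carbinol, which together set C3 and the temporary centre C4.

Step 14
Reactants: 21 (3R,4R,6E,9S,10S)-3-ethenyl-9-hydroxy-6,10-dimethyldodeca-6,11-dien-1-yn-4-yl (2S,3S)-2,3-dimethyloxirane-2-carboxylate
Product: 22 (3R,4R,6E,9S,10S)-3-ethenyl-6,10-dimethyl-9-[(2-methylpropanoyl)oxy]dodeca-6,11-dien-1-yn-4-yl (2S,3S)-2,3-dimethyloxirane-2-carboxylate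
Conditions: (i-PrCO)2O, DMAP (cat.), pyridine, CH2Cl2, 0 °C → rt
Reagents that add atoms: isobutyric anhydride, CC(C)C(=O)OC(=O)C(C)C
Why: DMAP-catalysed acylation should install the C3 isobutyrate with retention.

Step 15
Reactants: 22 (3R,4R,6E,9S,10S)-3-ethenyl-6,10-dimethyl-9-[(2-methylpropanoyl)oxy]dodeca-6,11-dien-1-yn-4-yl (2S,3S)-2,3-dimethyloxirane-2-carboxylate
Product: 23 2-(trimethylsilyl)ethyl (3R,4R,6E,9S,10S)-4-{[(2S,3S)-2,3-dimethyloxirane-2-carbonyl]oxy}-3-ethenyl-6,10-dimethyl-2-methylidene-9-[(2-methylpropanoyl)oxy]dodeca-6,11-dienoate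
Conditions: Pd(OAc)2 (2 mol%), 2-(diphenylphosphino)pyridine (8 mol%), MsOH (4 mol%), CO (10 bar), Me3SiCH2CH2OH (5 equiv), toluene, 45 °C
Reagents that add atoms: carbon monoxide, [C-]#[O+]; 2-(trimethylsilyl)ethanol, OCC[Si](C)(C)C
Why: Palladium-catalysed Markovnikov alkoxycarbonylation of the terminal alkyne should place the ester carbon on C11 and hydrogen on C13, giving the 2-substituted acrylate far faster than any reaction of the alkenes, with the pyridylphosphine buffering the acid co-catalyst.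

Step 16
Reactants: 23 2-(trimethylsilyl)ethyl (3R,4R,6E,9S,10S)-4-{[(2S,3S)-2,3-dimethyloxirane-2-carbonyl]oxy}-3-ethenyl-6,10-dimethyl-2-methylidene-9-[(2-methylpropanoyl)oxy]dodeca-6,11-dienoate
Product: 24 2-(trimethylsilyl)ethyl (3R,4R,6R,7R,9S,10S)-4-{[(2S,3S)-2,3-dimethyloxirane-2-carbonyl]oxy}-6,7-epoxy-3-ethenyl-6,10-dimethyl-2-methylidene-9-[(2-methylpropanoyl)oxy]dodec-11-enoate
Conditions: D-fructose-derived Shi ketone (0.3 equiv), KHSO5 (as Oxone, 2KHSO5·KHSO4·K2SO4), K2CO3, Bu4NHSO4 (cat.), MeCN/(MeO)2CH2/aq. borate buffer, 0 °C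
Reagents that add atoms: potassium peroxymonosulfate, [K+].[O-]S(=O)(=O)OO
Why: Shi epoxidation through the spiro dioxirane transition state should give the (1R,10R)-epoxide from the only electron-rich trisubstituted alkene, while the vinyl groups and the acrylate stay intact; it is placed before ring closure so that no trisubstituted alkene can divert the metathesis into a cyclopentene.

Step 17
Reactants: 24 2-(trimethylsilyl)ethyl (3R,4R,6R,7R,9S,10S)-4-{[(2S,3S)-2,3-dimethyloxirane-2-carbonyl]oxy}-6,7-epoxy-3-ethenyl-6,10-dimethyl-2-methylidene-9-[(2-methylpropanoyl)oxy]dodec-11-enoate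
Product: 25 2-(trimethylsilyl)ethyl (1R,3S,4S,5Z,7R,8R,10R)-8-{[(2S,3S)-2,3-dimethyloxirane-2-carbonyl]oxy}-1,10-epoxy-3-[(2-methylpropanoyl)oxy]germacra-5,11(13)-dien-12-oate
Conditions: second-generation Grubbs catalyst (10 mol%), toluene (1 mM), 80 °C, argon sparge
Reagents that add atoms: none
Why: Ring-closing metathesis of the two monosubstituted vinyl groups at high dilution should close the ten-membered ring at C5=C6 with loss of ethene; the Z-alkene is expected because cis-cyclodecenes are less strained than trans, and the 1,1-disubstituted acrylate reacts much more slowly.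

Step 18
Reactants: 25 2-(trimethylsilyl)ethyl (1R,3S,4S,5Z,7R,8R,10R)-8-{[(2S,3S)-2,3-dimethyloxirane-2-carbonyl]oxy}-1,10-epoxy-3-[(2-methylpropanoyl)oxy]germacra-5,11(13)-dien-12-oate
Product: 26 (1R,3S,4S,5Z,7R,8R,10R)-8-{[(2S,3S)-2,3-dimethyloxirane-2-carbonyl]oxy}-1,10-epoxy-3-[(2-methylpropanoyl)oxy]germacra-5,11(13)-dien-12-oic acid
Conditions: TBAF, THF, 0 °C; then AcOH (1.1 equiv)
Reagents that add atoms: none
Why: Fluoride-induced fragmentation of the 2-(trimethylsilyl)ethyl ester should free the C12 acid under conditions that spare the two other esters and both epoxides.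

Step 19
Reactants: 26 (1R,3S,4S,5Z,7R,8R,10R)-8-{[(2S,3S)-2,3-dimethyloxirane-2-carbonyl]oxy}-1,10-epoxy-3-[(2-methylpropanoyl)oxy]germacra-5,11(13)-dien-12-oic acid
Product: 29 (1R,3S,4Z,6R,7R,8R,10R)-8-{[(2S,3S)-2,3-dimethyloxirane-2-carbonyl]oxy}-1,10-epoxy-3-[(2-methylpropanoyl)oxy]germacra-4,11(13)-dien-12,6-olide (CNP0117882.1), via selenide 27 (not isolated), via selenoxide 28 (not isolated)
Conditions: N-(phenylseleno)phthalimide (1.2 equiv), CH2Cl2, −20 °C → rt; then pyridine, 30% H2O2, 0 °C → rt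
Reagents that add atoms: none
Why: This is a phenylselenolactonisation followed in the same flask by selenoxide syn-elimination, the classical selenium route from unsaturated acids to allylic lactones. The reagent transfers PhSe+ reversibly to the Z-alkene C5=C6 and the C12 carboxylate opens the seleniranium ion at C6 by anti addition in the 5-exo mode, which closes the lactone ring O–C6–C7–C11–C12 instead of the six-membered ring that attack at C5 would give. The new stereocentre C6 is controlled by C7: allylic strain in the Z-alkene and the ring hold H7 in the alkene plane, so the acid tethered through C11 can reach only one face of C6, selenium takes the other, and the trans-fused 6S lactone should result. Peroxide then gives selenoxide 28, whose five-membered syn-elimination takes the hydrogen on C4 and not the one on the oxygen-bearing C6, so the alkene moves to C4=C5. Since the crotylation fixed the C4 methyl trans to the selenium that the anti addition places on C5, this transition state holds C3 and C6 cis and should give the Z-alkene while the auxiliary centres C4 and C5 disappear. The step needs chemoselectivity for the ring alkene over the electron-poor C11=C13 methylene and tolerance of both epoxides, which the neutral selenium imide and pyridine-buffered peroxide are chosen to secure.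

Compound list
1 | pent-3-yn-1-ol | CC#CCCO | starting material
2 | tert-butyldimethyl(pent-3-yn-1-yloxy)silane | CC#CCCO[Si](C)(C)C(C)(C)C | intermediate
3 | chlorido{(2E)-5-[(tert-butyldimethylsilyl)oxy]pent-2-en-2-yl}bis(cyclopentadienyl)zirconium (not isolated) | C/C(=C\CCO[Si](C)(C)C(C)(C)C)[Zr](Cl)(C1C=CC=C1)C1C=CC=C1 | intermediate
4 | (E)-tert-butyl[(4-iodopent-3-en-1-yl)oxy]dimethylsilane | I/C(C)=C/CCO[Si](C)(C)C(C)(C)C | intermediate
5 | (2E)-penta-2,4-dien-1-ol | OC/C=C/C=C | starting material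
6 | [(2R,3R)-3-ethenyloxiran-2-yl]methanol | OC[C@H]1O[C@@H]1C=C | intermediate
7 | (2S,3R)-3-ethenyl-5-(trimethylsilyl)pent-4-yne-1,2-diol | OC[C@@H](O)[C@H](C=C)C#C[Si](C)(C)C | intermediate
8 | (2S,3R)-3-ethenyl-2-hydroxy-5-(trimethylsilyl)pent-4-yn-1-yl 4-methylbenzenesulfonate (not isolated) | Cc1ccc(cc1)S(=O)(=O)OC[C@@H](O)[C@H](C=C)C#C[Si](C)(C)C | intermediate
9 | trimethyl{(3R)-3-[(2S)-oxiran-2-yl]pent-4-en-1-yn-1-yl}silane | C1O[C@H]1[C@H](C=C)C#C[Si](C)(C)C | intermediate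
10 | methyl (2Z)-2-methylbut-2-enoate (methyl angelate) | C/C=C(/C)C(=O)OC | starting material
11 | (2Z)-2-methylbut-2-en-1-ol | C/C=C(/C)CO | intermediate
12 | [(2R,3S)-2,3-dimethyloxiran-2-yl]methanol | OC[C@@]1(C)O[C@H]1C | intermediate
13 | (2S,3S)-2,3-dimethyloxirane-2-carbaldehyde (not isolated) | O=C[C@@]1(C)O[C@H]1C | intermediate
14 | (2S,3S)-2,3-dimethyloxirane-2-carboxylic acid | OC(=O)[C@@]1(C)O[C@H]1C | intermediate
15 | [(2Z)-5-{[tert-butyl(dimethyl)silyl]oxy}pent-2-en-2-yl]lithium (not isolated; alkene geometry of 4 retained, the descriptor changes because lithium ranks below carbon) | [Li]/C(C)=C/CCO[Si](C)(C)C(C)(C)C | intermediate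
16 | (3R,4R,6E)-9-{[tert-butyl(dimethyl)silyl]oxy}-3-ethenyl-6-methyl-1-(trimethylsilyl)non-6-en-1-yn-4-ol | CC(C)(C)[Si](C)(C)OCC/C=C(\C)C[C@@H](O)[C@H](C=C)C#C[Si](C)(C)C | intermediate
17 | (2S,3S)-2,3-dimethyloxirane-2-carboxylic 2,4,6-trichlorobenzoic anhydride (not isolated) | O=C(OC(=O)c1c(Cl)cc(Cl)cc1Cl)[C@@]1(C)O[C@H]1C | intermediate
18 | (3R,4R,6E)-9-{[tert-butyl(dimethyl)silyl]oxy}-3-ethenyl-6-methyl-1-(trimethylsilyl)non-6-en-1-yn-4-yl (2S,3S)-2,3-dimethyloxirane-2-carboxylate | CC(C)(C)[Si](C)(C)OCC/C=C(\C)C[C@@H](OC(=O)[C@@]1(C)O[C@H]1C)[C@H](C=C)C#C[Si](C)(C)C | intermediate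
19 | (3R,4R,6E)-3-ethenyl-9-hydroxy-6-methylnon-6-en-1-yn-4-yl (2S,3S)-2,3-dimethyloxirane-2-carboxylate | OCC/C=C(\C)C[C@@H](OC(=O)[C@@]1(C)O[C@H]1C)[C@H](C=C)C#C | intermediate
20 | (3R,4R,6E)-3-ethenyl-6-methyl-9-oxonon-6-en-1-yn-4-yl (2S,3S)-2,3-dimethyloxirane-2-carboxylate | O=CC/C=C(\C)C[C@@H](OC(=O)[C@@]1(C)O[C@H]1C)[C@H](C=C)C#C | intermediate
21 | (3R,4R,6E,9S,10S)-3-ethenyl-9-hydroxy-6,10-dimethyldodeca-6,11-dien-1-yn-4-yl (2S,3S)-2,3-dimethyloxirane-2-carboxylate | C=C[C@H](C)[C@@H](O)C/C=C(\C)C[C@@H](OC(=O)[C@@]1(C)O[C@H]1C)[C@H](C=C)C#C | intermediate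
22 | (3R,4R,6E,9S,10S)-3-ethenyl-6,10-dimethyl-9-[(2-methylpropanoyl)oxy]dodeca-6,11-dien-1-yn-4-yl (2S,3S)-2,3-dimethyloxirane-2-carboxylate | C=C[C@H](C)[C@@H](OC(=O)C(C)C)C/C=C(\C)C[C@@H](OC(=O)[C@@]1(C)O[C@H]1C)[C@H](C=C)C#C | intermediate
23 | 2-(trimethylsilyl)ethyl (3R,4R,6E,9S,10S)-4-{[(2S,3S)-2,3-dimethyloxirane-2-carbonyl]oxy}-3-ethenyl-6,10-dimethyl-2-methylidene-9-[(2-methylpropanoyl)oxy]dodeca-6,11-dienoate | C=C[C@H](C)[C@@H](OC(=O)C(C)C)C/C=C(\C)C[C@@H](OC(=O)[C@@]1(C)O[C@H]1C)[C@H](C=C)C(=C)C(=O)OCC[Si](C)(C)C | intermediate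
24 | 2-(trimethylsilyl)ethyl (3R,4R,6R,7R,9S,10S)-4-{[(2S,3S)-2,3-dimethyloxirane-2-carbonyl]oxy}-6,7-epoxy-3-ethenyl-6,10-dimethyl-2-methylidene-9-[(2-methylpropanoyl)oxy]dodec-11-enoate | C=C[C@H](C)[C@@H](OC(=O)C(C)C)C[C@H]2O[C@]2(C)C[C@@H](OC(=O)[C@@]1(C)O[C@H]1C)[C@H](C=C)C(=C)C(=O)OCC[Si](C)(C)C | intermediate
25 | 2-(trimethylsilyl)ethyl (1R,3S,4S,5Z,7R,8R,10R)-8-{[(2S,3S)-2,3-dimethyloxirane-2-carbonyl]oxy}-1,10-epoxy-3-[(2-methylpropanoyl)oxy]germacra-5,11(13)-dien-12-oate | C[C@H]1/C=C\[C@H](C(=C)C(=O)OCC[Si](C)(C)C)[C@H](OC(=O)[C@@]2(C)O[C@H]2C)C[C@@]3(C)O[C@@H]3C[C@@H]1OC(=O)C(C)C | intermediate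
26 | (1R,3S,4S,5Z,7R,8R,10R)-8-{[(2S,3S)-2,3-dimethyloxirane-2-carbonyl]oxy}-1,10-epoxy-3-[(2-methylpropanoyl)oxy]germacra-5,11(13)-dien-12-oic acid | C[C@H]1/C=C\[C@H](C(=C)C(=O)O)[C@H](OC(=O)[C@@]2(C)O[C@H]2C)C[C@@]3(C)O[C@@H]3C[C@@H]1OC(=O)C(C)C | intermediate
27 | (1R,3S,4R,5S,6S,7R,8R,10R)-8-{[(2S,3S)-2,3-dimethyloxirane-2-carbonyl]oxy}-1,10-epoxy-3-[(2-methylpropanoyl)oxy]-5-(phenylselanyl)germacr-11(13)-en-12,6-olide (not isolated) | C=C1C(=O)O[C@@H]2[C@@H]([Se]c3ccccc3)[C@H](C)[C@@H](OC(=O)C(C)C)C[C@H]3O[C@]3(C)C[C@@H](OC(=O)[C@@]3(C)O[C@H]3C)[C@@H]12 | intermediate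
28 | Se-oxide of 27 (selenium configuration undefined; not isolated) | C=C1C(=O)O[C@@H]2[C@@H]([Se](=O)c3ccccc3)[C@H](C)[C@@H](OC(=O)C(C)C)C[C@H]3O[C@]3(C)C[C@@H](OC(=O)[C@@]3(C)O[C@H]3C)[C@@H]12 | intermediate
29 | (1R,3S,4Z,6R,7R,8R,10R)-8-{[(2S,3S)-2,3-dimethyloxirane-2-carbonyl]oxy}-1,10-epoxy-3-[(2-methylpropanoyl)oxy]germacra-4,11(13)-dien-12,6-olide (CNP0117882.1) | C=C1C(=O)O[C@@H]2/C=C(/C)[C@@H](OC(=O)C(C)C)C[C@H]3O[C@]3(C)C[C@@H](OC(=O)[C@@]3(C)O[C@H]3C)[C@@H]12 | target

Total step count: 19. Longest linear sequence: 14 steps (steps 3–5, then 9–19).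

Steps most likely to fail

Step 17 (ring-closing metathesis). Ring strain may divert the ruthenium carbene into intermolecular metathesis, and the ring that does close may form with E geometry or as an E/Z mixture, from which the syn-elimination of step 19 would give the wrong alkene. The fallback makes the E geometry productive by inverting the temporary centre C4. It sets out from aldehyde 20: crotylboration with (E)-crotyl-B(pin) under the same (R)-TRIP catalysis should give the anti adduct (3R,4R,6E,9S,10R)-3-ethenyl-9-hydroxy-6,10-dimethyldodeca-6,11-dien-1-yn-4-yl (2S,3S)-2,3-dimethyloxirane-2-carboxylate F1. Acylation as in step 14 gives its isobutyrate F2, alkoxycarbonylation as in step 15 the 2-(trimethylsilyl)ethyl acrylate F3, and Shi epoxidation as in step 16 the (6R,7R)-epoxide F4. Metathesis is then steered to, or the product separated as, the (5E)-cyclodecene ester F5, and fluoride gives the (5E)-acid F6. Anti selenolactonisation of the E-alkene gives the C4,C5-diastereomeric selenide F7 and oxidation the selenoxide F8, whose syn-elimination again holds C3 and C6 cis; the fallback comes back to the route at target 29.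

Step 15 (alkoxycarbonylation). Palladium hydride may migrate the two vinyl groups into conjugation, or the carbonyl may be delivered to the terminal alkyne carbon to give the linear ester. The fallback fixes the regiochemistry with a tin–iodine relay and sets out from alkyne 22. Hydrostannation with Bu3SnH under Mo(CO)3(CNtBu)3 catalysis (α-selective) should give (3S,4R,6E,9S,10S)-3-ethenyl-6,10-dimethyl-9-[(2-methylpropanoyl)oxy]-2-(tributylstannyl)dodeca-1,6,11-trien-4-yl (2S,3S)-2,3-dimethyloxirane-2-carboxylate F9. Iodine then gives the corresponding 2-iodo-1-alkene F10, and carbonylative esterification (PdCl2(PPh3)2, CO, Et3N, Me3SiCH2CH2OH) brings the sequence back to the route at ester 23.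

Step 19 (selenolactonisation and elimination). Seleninic peracid formed from the selenium by-product and peroxide may epoxidise the new C4=C5 alkene, the selenium electrophile may open the 1,10-epoxide, or the syn-elimination may be slow in the ring. The fallback replaces selenium by a catalytic oxidative lactonisation and sets out from acid 26: Pd(OCOCF3)2 (5 mol%), pyridine (20 mol%), Na2CO3, 3 Å MS, O2 (1 atm), toluene, 80 °C. Oxypalladation of C5=C6 by the carboxylate forms the same O–C6 bond, and β-hydride elimination of H4 moves the alkene to C4=C5. With anti oxypalladation and syn elimination the stereochemical course is the same as with selenium, and the fallback comes back to the route at target 29 without a new isolable compound.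

Further compounds
F1 | step 17 | (3R,4R,6E,9S,10R)-3-ethenyl-9-hydroxy-6,10-dimethyldodeca-6,11-dien-1-yn-4-yl (2S,3S)-2,3-dimethyloxirane-2-carboxylate | C=C[C@@H](C)[C@@H](O)C/C=C(\C)C[C@@H](OC(=O)[C@@]1(C)O[C@H]1C)[C@H](C=C)C#C
F2 | step 17 | (3R,4R,6E,9S,10R)-3-ethenyl-6,10-dimethyl-9-[(2-methylpropanoyl)oxy]dodeca-6,11-dien-1-yn-4-yl (2S,3S)-2,3-dimethyloxirane-2-carboxylate | C=C[C@@H](C)[C@@H](OC(=O)C(C)C)C/C=C(\C)C[C@@H](OC(=O)[C@@]1(C)O[C@H]1C)[C@H](C=C)C#C
F3 | step 17 | 2-(trimethylsilyl)ethyl (3R,4R,6E,9S,10R)-4-{[(2S,3S)-2,3-dimethyloxirane-2-carbonyl]oxy}-3-ethenyl-6,10-dimethyl-2-methylidene-9-[(2-methylpropanoyl)oxy]dodeca-6,11-dienoate | C=C[C@@H](C)[C@@H](OC(=O)C(C)C)C/C=C(\C)C[C@@H](OC(=O)[C@@]1(C)O[C@H]1C)[C@H](C=C)C(=C)C(=O)OCC[Si](C)(C)C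
F4 | step 17 | 2-(trimethylsilyl)ethyl (3R,4R,6R,7R,9S,10R)-4-{[(2S,3S)-2,3-dimethyloxirane-2-carbonyl]oxy}-6,7-epoxy-3-ethenyl-6,10-dimethyl-2-methylidene-9-[(2-methylpropanoyl)oxy]dodec-11-enoate | C=C[C@@H](C)[C@@H](OC(=O)C(C)C)C[C@H]2O[C@]2(C)C[C@@H](OC(=O)[C@@]1(C)O[C@H]1C)[C@H](C=C)C(=C)C(=O)OCC[Si](C)(C)C
F5 | step 17 | 2-(trimethylsilyl)ethyl (1R,3S,4R,5E,7R,8R,10R)-8-{[(2S,3S)-2,3-dimethyloxirane-2-carbonyl]oxy}-1,10-epoxy-3-[(2-methylpropanoyl)oxy]germacra-5,11(13)-dien-12-oate | C[C@@H]1/C=C/[C@H](C(=C)C(=O)OCC[Si](C)(C)C)[C@H](OC(=O)[C@@]2(C)O[C@H]2C)C[C@@]3(C)O[C@@H]3C[C@@H]1OC(=O)C(C)C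
F6 | step 17 | (1R,3S,4R,5E,7R,8R,10R)-8-{[(2S,3S)-2,3-dimethyloxirane-2-carbonyl]oxy}-1,10-epoxy-3-[(2-methylpropanoyl)oxy]germacra-5,11(13)-dien-12-oic acid | C[C@@H]1/C=C/[C@H](C(=C)C(=O)O)[C@H](OC(=O)[C@@]2(C)O[C@H]2C)C[C@@]3(C)O[C@@H]3C[C@@H]1OC(=O)C(C)C
F7 | step 17 | (1R,3S,4S,5R,6S,7R,8R,10R)-8-{[(2S,3S)-2,3-dimethyloxirane-2-carbonyl]oxy}-1,10-epoxy-3-[(2-methylpropanoyl)oxy]-5-(phenylselanyl)germacr-11(13)-en-12,6-olide | C=C1C(=O)O[C@@H]2[C@H]([Se]c3ccccc3)[C@@H](C)[C@@H](OC(=O)C(C)C)C[C@H]3O[C@]3(C)C[C@@H](OC(=O)[C@@]3(C)O[C@H]3C)[C@@H]12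
F8 | step 17 | Se-oxide of F7 (selenium configuration undefined) | C=C1C(=O)O[C@@H]2[C@H]([Se](=O)c3ccccc3)[C@@H](C)[C@@H](OC(=O)C(C)C)C[C@H]3O[C@]3(C)C[C@@H](OC(=O)[C@@]3(C)O[C@H]3C)[C@@H]12
F9 | step 15 | (3S,4R,6E,9S,10S)-3-ethenyl-6,10-dimethyl-9-[(2-methylpropanoyl)oxy]-2-(tributylstannyl)dodeca-1,6,11-trien-4-yl (2S,3S)-2,3-dimethyloxirane-2-carboxylate | C=C[C@H](C)[C@@H](OC(=O)C(C)C)C/C=C(\C)C[C@@H](OC(=O)[C@@]1(C)O[C@H]1C)[C@H](C=C)C(=C)[Sn](CCCC)(CCCC)CCCC
F10 | step 15 | (3S,4R,6E,9S,10S)-3-ethenyl-2-iodo-6,10-dimethyl-9-[(2-methylpropanoyl)oxy]dodeca-1,6,11-trien-4-yl (2S,3S)-2,3-dimethyloxirane-2-carboxylate | C=C[C@H](C)[C@@H](OC(=O)C(C)C)C/C=C(\C)C[C@@H](OC(=O)[C@@]1(C)O[C@H]1C)[C@H](C=C)C(=C)I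
F0 | step 19 | none | none
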